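**Retrosynthetic overview**
1. The angelate (C2–O, installed last) and the p-anisoate (C6–O) are cut back to a bicyclic 2,4,6-triol core carrying a silyl ether at O2.
2. The seven-membered ring is formed last, by ring-closing metathesis (C8=C9) between a C1 allyl arm and a C6 methallyl arm.
3. Key C–C bond: C6–C7, by intermolecular chelation-controlled carbonyl methallylation of a cyclopentane β-hydroxy aldehyde (sets C6).
4. C4 comes from iPr–Ce addition to a ketone, C2 from an OH-directed reduction, and C5/C1 from Michael addition of lithio-1,3-dithiane plus enolate allylation on (R)-4-silyloxy-2-methylcyclopentenone.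
5. The five-membered ring is formed first, by Piancatelli rearrangement of 1-(furan-2-yl)ethanol, and resolved with a lipase.

**Conventions and assumption**
- Positions are given in daucane numbering: C1 = quaternary C–CH3, C2 = CH–OAng, C3 = CH2, C4 = C(OH)iPr, C5 = ring-fusion CH, C6 = CH–O-anisoyl, C7–C10 = rest of the seven-membered ring. β is the face of the C1 methyl group. The target is read as 2β-angeloyloxy-6α-(p-anisoyloxy)dauc-8-en-4β-ol.
- Numbered coupling partners stand under Reactants; the line "Reagents that add atoms" holds only reagents without a number.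

Step 1
Reactants: 1 1-(furan-2-yl)ethanol
Product: 2 (±)-trans-4-hydroxy-5-methylcyclopent-2-en-1-one
Conditions: ZnCl2, dioxane/H2O (1:1), reflux
Reagents that add atoms: water, O
Why: Piancatelli rearrangement of a 2-furylcarbinol (water attack, ring opening, conrotatory 4π-electrocyclisation) gives the trans-4-hydroxy-5-alkylcyclopentenone.

Step 2
Reactants: 2 (±)-trans-4-hydroxy-5-methylcyclopent-2-en-1-one
Product: 3 (±)-4-hydroxy-2-methylcyclopent-2-en-1-one
Conditions: phosphate buffer pH 8, dioxane/H2O, 60 °C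
Reagents that add atoms: water, O
Why: Base-mediated conjugate hydration and β-elimination (1,3-transposition) moves the system to the more stable 2-alkyl-4-hydroxy enone, the standard follow-up to a Piancatelli rearrangement.

Step 3
Reactants: 3 (±)-4-hydroxy-2-methylcyclopent-2-en-1-one
Product: 4 (R)-4-acetoxy-2-methylcyclopent-2-en-1-one
Conditions: porcine pancreatic lipase, vinyl acetate, MTBE, rt, stopped at about 45% conversion; unreacted (S)-3 removed by chromatography
Reagents that add atoms: vinyl acetate, C=COC(C)=O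
Why: Lipase-catalysed kinetic resolution by irreversible transesterification acylates the R alcohol of 2-alkyl-4-hydroxycyclopentenones, which fixes the absolute configuration of the whole route.

Step 4
Reactants: 4 (R)-4-acetoxy-2-methylcyclopent-2-en-1-one
Product: 5 (R)-4-hydroxy-2-methylcyclopent-2-en-1-one
Conditions: porcine pancreatic lipase, 0.1 M phosphate buffer pH 7, rt
Reagents that add atoms: none
Why: Enzymatic ester hydrolysis at neutral pH frees the alcohol without the β-elimination that base causes in 4-acyloxycyclopentenones, and the second enzymatic pass raises the ee further.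

Step 5
Reactants: 5 (R)-4-hydroxy-2-methylcyclopent-2-en-1-one
Product: 6 (R)-4-(tert-butyldimethylsilyloxy)-2-methylcyclopent-2-en-1-one
Conditions: TBSCl, imidazole, DMF, 0 °C to rt
Reagents that add atoms: tert-butyldimethylsilyl chloride, CC(C)(C)[Si](C)(C)Cl
Why: Standard silylation gives the bulky 4-silyloxy group that shields the α face of the enone in the next step.

Step 6
Reactants: 6 (R)-4-(tert-butyldimethylsilyloxy)-2-methylcyclopent-2-en-1-one; 7 1,3-dithiane; 8 allyl bromide
Product: 11 (2R,3R,4R)-2-allyl-4-(tert-butyldimethylsilyloxy)-3-(1,3-dithian-2-yl)-2-methylcyclopentan-1-one, via 2-lithio-1,3-dithiane 9 (not isolated), via lithium enolate 10 (not isolated)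
Conditions: n-BuLi, THF, −30 °C; HMPA, −78 °C; 6; then 8, −78 to −40 °C
Reagents that add atoms: none
Why: Michael addition of the sulfur-stabilised Corey–Seebach anion (1,4-selective in HMPA) occurs anti to the OTBS group and sets C5, and C-allylation of the resulting regiodefined enolate occurs anti to the new dithianyl group and sets the quaternary C1 (methyl β, allyl α).

Step 7
Reactants: 11 (2R,3R,4R)-2-allyl-4-(tert-butyldimethylsilyloxy)-3-(1,3-dithian-2-yl)-2-methylcyclopentan-1-one
Product: 12 (2R,3R,4R)-2-allyl-3-(1,3-dithian-2-yl)-4-hydroxy-2-methylcyclopentan-1-one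
Conditions: 48% aq. HF, MeCN, 0 °C
Reagents that add atoms: none
Why: Acidic desilylation frees the β-hydroxy ketone without the E1cB loss of water that fluoride base would cause.

Step 8
Reactants: 12 (2R,3R,4R)-2-allyl-3-(1,3-dithian-2-yl)-4-hydroxy-2-methylcyclopentan-1-one
Product: 13 (1R,3R,4R,5R)-4-allyl-5-(1,3-dithian-2-yl)-4-methylcyclopentane-1,3-diol
Conditions: Me4NBH(OAc)3, MeCN/AcOH (1:1), −30 °C
Reagents that add atoms: none
Why: Evans–Saksena hydroxyl-directed reduction delivers hydride intramolecularly from the α C4–OH to the α face of the C2 ketone, giving the anti-1,3-diol with the C2 hydroxyl β (cis to the C1 methyl).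

Step 9
Reactants: 13 (1R,3R,4R,5R)-4-allyl-5-(1,3-dithian-2-yl)-4-methylcyclopentane-1,3-diol
Product: 14 (1R,2R,3R,4R)-2-allyl-3-(1,3-dithian-2-yl)-2-methyl-4-(triethylsilyloxy)cyclopentan-1-ol
Conditions: TESCl (1.05 equiv), imidazole, CH2Cl2, −40 °C
Reagents that add atoms: chlorotriethylsilane, CC[Si](Cl)(CC)CC
Why: Sterically controlled monosilylation takes the C4 hydroxyl, because the C2 hydroxyl is neopentylic (next to the quaternary C1).

Step 10
Reactants: 14 (1R,2R,3R,4R)-2-allyl-3-(1,3-dithian-2-yl)-2-methyl-4-(triethylsilyloxy)cyclopentan-1-ol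
Product: 15 tert-butyl{[(1R,2R,3R,4R)-2-allyl-3-(1,3-dithian-2-yl)-2-methyl-4-(triethylsilyloxy)cyclopentyl]oxy}dimethylsilane
Conditions: TBSOTf, 2,6-lutidine, CH2Cl2, 0 °C
Reagents that add atoms: tert-butyldimethylsilyl trifluoromethanesulfonate, CC(C)(C)[Si](C)(C)OS(=O)(=O)C(F)(F)F
Why: The silyl triflate silylates even the hindered C2 hydroxyl and gives the robust ether that protects O2 until the end.

Step 11
Reactants: 15 tert-butyl{[(1R,2R,3R,4R)-2-allyl-3-(1,3-dithian-2-yl)-2-methyl-4-(triethylsilyloxy)cyclopentyl]oxy}dimethylsilane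
Product: 16 (1R,2R,3R,4R)-3-allyl-4-(tert-butyldimethylsilyloxy)-2-(1,3-dithian-2-yl)-3-methylcyclopentan-1-ol
Conditions: PPTS (cat.), MeOH/CH2Cl2, 0 °C
Reagents that add atoms: none
Why: Mild acidic methanolysis removes the triethylsilyl ether far faster than the hindered TBS ether, so only the C4 hydroxyl is freed.

Step 12
Reactants: 16 (1R,2R,3R,4R)-3-allyl-4-(tert-butyldimethylsilyloxy)-2-(1,3-dithian-2-yl)-3-methylcyclopentan-1-ol
Product: 17 (2R,3R,4R)-3-allyl-4-(tert-butyldimethylsilyloxy)-2-(1,3-dithian-2-yl)-3-methylcyclopentan-1-one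
Conditions: SO3·pyridine, DMSO, iPr2NEt, CH2Cl2, 0 °C
Reagents that add atoms: none
Why: Parikh–Doering oxidation gives the C4 ketone under conditions that leave the dithiane sulfur atoms and the β-silyloxy group untouched.

Step 13
Reactants: 17 (2R,3R,4R)-3-allyl-4-(tert-butyldimethylsilyloxy)-2-(1,3-dithian-2-yl)-3-methylcyclopentan-1-one; 18 isopropylmagnesium chloride
Product: 20 (1R,2R,3R,4R)-3-allyl-4-(tert-butyldimethylsilyloxy)-2-(1,3-dithian-2-yl)-1-isopropyl-3-methylcyclopentan-1-ol, via isopropylcerium dichloride 19 (not isolated)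
Conditions: 18, anhydrous CeCl3, THF, −78 °C; then 17, −78 to 0 °C
Reagents that add atoms: none
Why: The weakly basic organocerium reagent (Imamoto 1,2-addition) adds without enolisation or reduction, from the α face anti to the adjacent β-dithianyl group, so C4 carries isopropyl α and hydroxyl β.

Step 14
Reactants: 20 (1R,2R,3R,4R)-3-allyl-4-(tert-butyldimethylsilyloxy)-2-(1,3-dithian-2-yl)-1-isopropyl-3-methylcyclopentan-1-ol
Product: 21 (1R,2R,3R,5R)-2-allyl-3-(tert-butyldimethylsilyloxy)-5-hydroxy-5-isopropyl-2-methylcyclopentane-1-carbaldehyde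
Conditions: MeI, CaCO3, MeCN/H2O (9:1), 45 °C
Reagents that add atoms: water, O
Why: Alkylative hydrolysis of the dithiane (S-methylation, then water) unmasks the C6 aldehyde under near-neutral conditions that spare the alkene, the silyl ether and the β-hydroxy aldehyde.

Step 15
Reactants: 21 (1R,2R,3R,5R)-2-allyl-3-(tert-butyldimethylsilyloxy)-5-hydroxy-5-isopropyl-2-methylcyclopentane-1-carbaldehyde; 22 2-methylallyl bromide
Product: 24 (1R,2S,3R,4R)-3-allyl-4-(tert-butyldimethylsilyloxy)-2-[(1S)-1-hydroxy-3-methylbut-3-en-1-yl]-1-isopropyl-3-methylcyclopentan-1-ol, via 2-methylallylindium dibromide 23 (not isolated)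
Conditions: In powder, THF/H2O (1:1), rt
Reagents that add atoms: none
Why: In this indium-mediated Barbier carbonyl allylation (the key fragment union) the aldehyde is held in a six-membered chelate with the cis C4 hydroxyl and is attacked on the face away from C1 and its methyl group, which gives the 6S carbinol (Cram-chelate control).

Step 16
Reactants: 24 (1R,2S,3R,4R)-3-allyl-4-(tert-butyldimethylsilyloxy)-2-[(1S)-1-hydroxy-3-methylbut-3-en-1-yl]-1-isopropyl-3-methylcyclopentan-1-ol; 25 4-methoxybenzoyl chloride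
Product: 26 (1S)-1-[(1S,2R,3R,5R)-2-allyl-3-(tert-butyldimethylsilyloxy)-5-hydroxy-5-isopropyl-2-methylcyclopentyl]-3-methylbut-3-en-1-yl 4-methoxybenzoate
Conditions: Et3N, DMAP, CH2Cl2, rt to 40 °C
Reagents that add atoms: none
Why: DMAP-catalysed acylation esterifies the secondary C6 hydroxyl only, since the tertiary C4 hydroxyl does not react and O2 is silylated.

Step 17
Reactants: 26 (1S)-1-[(1S,2R,3R,5R)-2-allyl-3-(tert-butyldimethylsilyloxy)-5-hydroxy-5-isopropyl-2-methylcyclopentyl]-3-methylbut-3-en-1-yl 4-methoxybenzoate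
Product: 27 (1R,3R,3aS,4S,8aR)-1-(tert-butyldimethylsilyloxy)-3-hydroxy-3-isopropyl-6,8a-dimethyl-1,2,3,3a,4,5,8,8a-octahydroazulen-4-yl 4-methoxybenzoate
Conditions: Grubbs II (10 mol%), CH2Cl2 (5 mM), 40 °C
Reagents that add atoms: none
Why: Ring-closing metathesis between the allyl and methallyl arms, which are trans on the cyclopentane, closes the trans-fused cycloheptene with the trisubstituted C8=C9 bond and releases ethylene.

Step 18
Reactants: 27 (1R,3R,3aS,4S,8aR)-1-(tert-butyldimethylsilyloxy)-3-hydroxy-3-isopropyl-6,8a-dimethyl-1,2,3,3a,4,5,8,8a-octahydroazulen-4-yl 4-methoxybenzoate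
Product: 28 (1R,3R,3aS,4S,8aR)-1,3-dihydroxy-3-isopropyl-6,8a-dimethyl-1,2,3,3a,4,5,8,8a-octahydroazulen-4-yl 4-methoxybenzoate
Conditions: HF·pyridine, pyridine/THF, 0 °C to rt
Reagents that add atoms: none
Why: Buffered HF removes the TBS ether without the ester migration that basic fluoride could cause and without harming the tertiary alcohol or the alkene.

Step 19
Reactants: 28 (1R,3R,3aS,4S,8aR)-1,3-dihydroxy-3-isopropyl-6,8a-dimethyl-1,2,3,3a,4,5,8,8a-octahydroazulen-4-yl 4-methoxybenzoate; 29 angelic acid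
Product: 31 (1R,3R,3aS,4S,8aR)-3-hydroxy-3-isopropyl-4-[(4-methoxybenzoyl)oxy]-6,8a-dimethyl-1,2,3,3a,4,5,8,8a-octahydroazulen-1-yl (2Z)-2-methylbut-2-enoate, via angelic 2,4,6-trichlorobenzoic anhydride 30 (not isolated)
Conditions: 29, 2,4,6-trichlorobenzoyl chloride, Et3N, toluene, rt; then 28, 80 °C
Reagents that add atoms: none
Why: Yamaguchi-type mixed-anhydride esterification run without DMAP acylates the secondary C2 hydroxyl at the less hindered angeloyl carbonyl and avoids the nucleophile-induced Z-to-E isomerisation to the tiglate, while the tertiary C4 hydroxyl stays free.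

**Compound list**
1 | 1-(furan-2-yl)ethanol (racemic) | CC(O)c1ccco1 | starting material
2 | (±)-trans-4-hydroxy-5-methylcyclopent-2-en-1-one (racemate, one enantiomer drawn) | C[C@H]1[C@H](O)C=CC1=O | intermediate
3 | (±)-4-hydroxy-2-methylcyclopent-2-en-1-one | CC1=CC(O)CC1=O | intermediate
4 | (R)-4-acetoxy-2-methylcyclopent-2-en-1-one | O=C1C[C@@H](OC(C)=O)C=C1C | intermediate
5 | (R)-4-hydroxy-2-methylcyclopent-2-en-1-one | O=C1C[C@@H](O)C=C1C | intermediate
6 | (R)-4-(tert-butyldimethylsilyloxy)-2-methylcyclopent-2-en-1-one | O=C1C[C@@H](O[Si](C)(C)C(C)(C)C)C=C1C | intermediate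
7 | 1,3-dithiane | C1SCCCS1 | starting material
8 | allyl bromide | C=CCBr | starting material
9 | 2-lithio-1,3-dithiane | [Li]C1SCCCS1 | intermediate
10 | lithium (3R,4R)-4-(tert-butyldimethylsilyloxy)-3-(1,3-dithian-2-yl)-2-methylcyclopent-1-en-1-olate | CC1=C(O[Li])C[C@@H](O[Si](C)(C)C(C)(C)C)[C@@H]1C1SCCCS1 | intermediate
11 | (2R,3R,4R)-2-allyl-4-(tert-butyldimethylsilyloxy)-3-(1,3-dithian-2-yl)-2-methylcyclopentan-1-one | O=C1C[C@@H](O[Si](C)(C)C(C)(C)C)[C@H](C2SCCCS2)[C@@]1(C)CC=C | intermediate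
12 | (2R,3R,4R)-2-allyl-3-(1,3-dithian-2-yl)-4-hydroxy-2-methylcyclopentan-1-one | O=C1C[C@@H](O)[C@H](C2SCCCS2)[C@@]1(C)CC=C | intermediate
13 | (1R,3R,4R,5R)-4-allyl-5-(1,3-dithian-2-yl)-4-methylcyclopentane-1,3-diol | O[C@@H]1C[C@@H](O)[C@H](C2SCCCS2)[C@@]1(C)CC=C | intermediate
14 | (1R,2R,3R,4R)-2-allyl-3-(1,3-dithian-2-yl)-2-methyl-4-(triethylsilyloxy)cyclopentan-1-ol | O[C@@H]1C[C@@H](O[Si](CC)(CC)CC)[C@H](C2SCCCS2)[C@@]1(C)CC=C | intermediate
15 | tert-butyl{[(1R,2R,3R,4R)-2-allyl-3-(1,3-dithian-2-yl)-2-methyl-4-(triethylsilyloxy)cyclopentyl]oxy}dimethylsilane | CC(C)(C)[Si](C)(C)O[C@@H]1C[C@@H](O[Si](CC)(CC)CC)[C@H](C2SCCCS2)[C@@]1(C)CC=C | intermediate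
16 | (1R,2R,3R,4R)-3-allyl-4-(tert-butyldimethylsilyloxy)-2-(1,3-dithian-2-yl)-3-methylcyclopentan-1-ol | CC(C)(C)[Si](C)(C)O[C@@H]1C[C@@H](O)[C@H](C2SCCCS2)[C@@]1(C)CC=C | intermediate
17 | (2R,3R,4R)-3-allyl-4-(tert-butyldimethylsilyloxy)-2-(1,3-dithian-2-yl)-3-methylcyclopentan-1-one | CC(C)(C)[Si](C)(C)O[C@@H]1CC(=O)[C@H](C2SCCCS2)[C@@]1(C)CC=C | intermediate
18 | isopropylmagnesium chloride | CC(C)[Mg]Cl | starting material
19 | isopropylcerium dichloride | CC(C)[Ce](Cl)Cl | intermediate
20 | (1R,2R,3R,4R)-3-allyl-4-(tert-butyldimethylsilyloxy)-2-(1,3-dithian-2-yl)-1-isopropyl-3-methylcyclopentan-1-ol | CC(C)(C)[Si](C)(C)O[C@@H]1C[C@@](O)(C(C)C)[C@H](C2SCCCS2)[C@@]1(C)CC=C | intermediate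
21 | (1R,2R,3R,5R)-2-allyl-3-(tert-butyldimethylsilyloxy)-5-hydroxy-5-isopropyl-2-methylcyclopentane-1-carbaldehyde | CC(C)(C)[Si](C)(C)O[C@@H]1C[C@@](O)(C(C)C)[C@H](C=O)[C@@]1(C)CC=C | intermediate
22 | 2-methylallyl bromide (3-bromo-2-methylprop-1-ene) | CC(=C)CBr | starting material
23 | (2-methylallyl)indium dibromide (drawn as the monoallyl component of the organoindium sesquibromide formed from In and 22) | CC(=C)C[In](Br)Br | intermediate
24 | (1R,2S,3R,4R)-3-allyl-4-(tert-butyldimethylsilyloxy)-2-[(1S)-1-hydroxy-3-methylbut-3-en-1-yl]-1-isopropyl-3-methylcyclopentan-1-ol | CC(C)(C)[Si](C)(C)O[C@@H]1C[C@@](O)(C(C)C)[C@H]([C@@H](O)CC(C)=C)[C@@]1(C)CC=C | intermediate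
25 | 4-methoxybenzoyl chloride | COc1ccc(cc1)C(Cl)=O | starting material
26 | (1S)-1-[(1S,2R,3R,5R)-2-allyl-3-(tert-butyldimethylsilyloxy)-5-hydroxy-5-isopropyl-2-methylcyclopentyl]-3-methylbut-3-en-1-yl 4-methoxybenzoate | CC(C)(C)[Si](C)(C)O[C@@H]1C[C@@](O)(C(C)C)[C@H]([C@@H](OC(=O)c2ccc(OC)cc2)CC(C)=C)[C@@]1(C)CC=C | intermediate
27 | (1R,3R,3aS,4S,8aR)-1-(tert-butyldimethylsilyloxy)-3-hydroxy-3-isopropyl-6,8a-dimethyl-1,2,3,3a,4,5,8,8a-octahydroazulen-4-yl 4-methoxybenzoate | CC(C)(C)[Si](C)(C)O[C@@H]1C[C@@](O)(C(C)C)[C@@H]2[C@@H](OC(=O)c3ccc(OC)cc3)CC(C)=CC[C@]21C | intermediate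
28 | (1R,3R,3aS,4S,8aR)-1,3-dihydroxy-3-isopropyl-6,8a-dimethyl-1,2,3,3a,4,5,8,8a-octahydroazulen-4-yl 4-methoxybenzoate | O[C@@H]1C[C@@](O)(C(C)C)[C@@H]2[C@@H](OC(=O)c3ccc(OC)cc3)CC(C)=CC[C@]21C | intermediate
29 | angelic acid, (2Z)-2-methylbut-2-enoic acid | C/C=C(/C)C(=O)O | starting material
30 | angelic 2,4,6-trichlorobenzoic anhydride | C/C=C(/C)C(=O)OC(=O)c1c(Cl)cc(Cl)cc1Cl | intermediate
31 | (1R,3R,3aS,4S,8aR)-3-hydroxy-3-isopropyl-4-[(4-methoxybenzoyl)oxy]-6,8a-dimethyl-1,2,3,3a,4,5,8,8a-octahydroazulen-1-yl (2Z)-2-methylbut-2-enoate (CNP0204191.1) | C/C=C(/C)C(=O)O[C@@H]1C[C@@](O)(C(C)C)[C@@H]2[C@@H](OC(=O)c3ccc(OC)cc3)CC(C)=CC[C@]21C | target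

**Step count and risks**
Total step count: 19.
Longest linear sequence: 19 steps (1 to 31); compounds 7, 8, 18, 22, 25 and 29 are bought.

The three steps most likely to fail:

Step 6. The strongly basic dithiane anion may add 1,2 to the enone or trigger loss of the silyloxy group. The fallback sets out from 6 and comes back at 11, and swaps the sulfur-stabilised carbanion for a non-basic copper reagent that carries a masked hydroxymethyl group. CuI-catalysed 1,4-addition of (isopropoxydimethylsilyl)methylmagnesium chloride to 6 (THF, −78 °C, anti to OTBS) gives the chloromagnesium enolate F1. F1 is allylated in the same flask with 8 and HMPA to give the silylmethyl ketone F2. Tamao oxidation (H2O2, KF, KHCO3, THF/MeOH) gives the hydroxymethyl ketone F3. Dess–Martin oxidation gives the keto aldehyde F4. Aldehyde-selective thioacetalisation with propane-1,3-dithiol (MgBr2·OEt2, Et2O) then gives 11.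

Step 15. The aldehyde is very hindered, and the C6 configuration depends on chelation by the free C4 hydroxyl. The fallback sets out from 21 and comes back at 24, and replaces substrate (chelate) control by reagent control. (−)-B-(2-methylallyl)diisopinocampheylborane F5 is made in the flask from (−)-Ipc2BOMe (derived from (+)-α-pinene) and 2-methylallylmagnesium chloride, and is added to 21 in Et2O at −78 °C, where the hindered tertiary hydroxyl does not consume the reagent. Work-up with NaOH/H2O2 gives 24. This antipode of the Brown reagent gives the S carbinol when the aldehyde substituent outranks the allyl CH2, as it does here.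

Step 19. The C2 hydroxyl is neopentylic, and the angelate can isomerise to the tiglate. The fallback sets out from 28 and comes back at 31, and builds the Z alkene on the substrate instead of transferring it. Esterification of 28 with 2-[bis(2,2,2-trifluoroethoxy)phosphoryl]propanoic acid (DCC, DMAP, CH2Cl2) gives the phosphonate ester F6. KHMDS and 18-crown-6 (THF, −78 °C) give the potassium phosphonate F7. F7 reacts with acetaldehyde in a Z-selective Still–Gennari olefination to give 31.

**Further compounds**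
F1 | step 6 | chloromagnesium enolate, 4-(tert-butyldimethylsilyloxy)-3-{[isopropoxy(dimethyl)silyl]methyl}-2-methylcyclopent-1-en-1-olate (3,4-trans, configuration as in 10) | CC1=C(O[Mg]Cl)C[C@@H](O[Si](C)(C)C(C)(C)C)[C@@H]1C[Si](C)(C)OC(C)C
F2 | step 6 | 2-allyl-4-(tert-butyldimethylsilyloxy)-3-{[isopropoxy(dimethyl)silyl]methyl}-2-methylcyclopentan-1-one (configuration as in 11) | O=C1C[C@@H](O[Si](C)(C)C(C)(C)C)[C@H](C[Si](C)(C)OC(C)C)[C@@]1(C)CC=C
F3 | step 6 | 2-allyl-4-(tert-butyldimethylsilyloxy)-3-(hydroxymethyl)-2-methylcyclopentan-1-one (configuration as in 11) | O=C1C[C@@H](O[Si](C)(C)C(C)(C)C)[C@H](CO)[C@@]1(C)CC=C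
F4 | step 6 | 2-allyl-5-(tert-butyldimethylsilyloxy)-2-methyl-3-oxocyclopentane-1-carbaldehyde (configuration as in 11) | O=C1C[C@@H](O[Si](C)(C)C(C)(C)C)[C@H](C=O)[C@@]1(C)CC=C
F5 | step 15 | (−)-B-(2-methylallyl)diisopinocampheylborane | CC(=C)CB([C@@H]1C[C@@H]2C[C@H]([C@H]1C)C2(C)C)[C@@H]1C[C@@H]2C[C@H]([C@H]1C)C2(C)C
F6 | step 19 | (1R,3R,3aS,4S,8aR)-3-hydroxy-3-isopropyl-4-[(4-methoxybenzoyl)oxy]-6,8a-dimethyl-1,2,3,3a,4,5,8,8a-octahydroazulen-1-yl 2-[bis(2,2,2-trifluoroethoxy)phosphoryl]propanoate (both epimers at the phosphonate carbon) | CC(C(=O)O[C@@H]1C[C@@](O)(C(C)C)[C@@H]2[C@@H](OC(=O)c3ccc(OC)cc3)CC(C)=CC[C@]21C)P(=O)(OCC(F)(F)F)OCC(F)(F)F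
F7 | step 19 | potassium salt of the phosphonate carbanion of F6 | [K+].C[C-](C(=O)O[C@@H]1C[C@@](O)(C(C)C)[C@@H]2[C@@H](OC(=O)c3ccc(OC)cc3)CC(C)=CC[C@]21C)P(=O)(OCC(F)(F)F)OCC(F)(F)F
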